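The earlier runs and the new flask come from a simulation for an exercise; scatter was added.

Late in the runs, at 90.0 s, Friday's and Monday's readings averaged 17.4% left-handed product and 6.65% right-handed product, in percent of both substrates charged.

| flask | left-handed substrate | right-handed substrate | solid reagent | remark | time |
|---|---|---|---|---|---|
| Friday's | 0.067 M | 0.067 M | 0.20 M | run made earlier |  |
| Monday's | 0.15 M | 0.15 M | 0.20 M | run made earlier |  |
| Wednesday's | 0.10 M | 0.10 M | 0.10 M | run made earlier |  |
| flask | 0.10 M | 0.10 M | 0.200 M |  | 2.0 min |

| run | time / s | left-handed product / % | right-handed product / % |
|---|---|---|---|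
| Friday's | 15.0 | 3.5 | 0 |
| Friday's | 30.0 | 6.3 | 3.9 |
| Friday's | 40.0 | 8.9 | 2.2 |
| Friday's | 60.0 | 12.0 | 3.0 |
| Friday's | 80.0 | 18.6 | 5.0 |
| Friday's | 90.0 | 16.4 | 6.7 |
| Monday's | 10.0 | 0.6 | 1.9 |
| Monday's | 15.0 | 2.9 | 0 |
| Monday's | 25.0 | 5.8 | 0 |
| Monday's | 40.0 | 10.7 | 2.6 |
| Monday's | 60.0 | 12.1 | 3.7 |
| Monday's | 80.0 | 16.4 | 6.6 |
| Monday's | 90.0 | 18.4 | 6.6 |
| Wednesday's | 10.0 | 1.4 | 0.3 |
| Wednesday's | 15.0 | 3.3 | 0.8 |
| Wednesday's | 25.0 | 4.1 | 1.1 |
| Wednesday's | 50.0 | 9.8 | 2.3 |
| Wednesday's | 90.0 | 11.7 | 3.5 |

(each reading ± 1 percentage point)

- partner is single-handed; left-handed substrate and right-handed substrate are mirror images of each other, charged as a racemate, each of them at the stated concentration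
- solid, in amounts per volume of the solution: solid reagent
- what was read earlier has a scatter of 1 percentage point, one standard deviation
- at the start none of the solid reagent is in solution
- an excess is the difference of the two amounts in percent of their sum
- an excess is below zero if the other one leads
- the handed part of partner does not stay in what it makes, so the products of the two hands are mirror images too

- left-handed product and right-handed product together, in percent of the left-handed substrate and right-handed substrate charged together, at 2.0 min
- excess of left-handed product over right-handed product in the product at 2.0 min
- whether the exchange between left-handed substrate and right-handed substrate keeps pace with the reaction: how far the product's excess at 2.0 min gets from its value without exchange to its value with instant exchange (above 80% keeps pace, below 20% hardly takes part, else lags behind)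

Each hand is half of the charge, so I worked with the fraction of each that these readings had not put into product: 0.652 of the left-handed substrate and 0.867 of the right-handed. If the hands do not exchange, one fraction left is the other raised to a fixed power, and the ratio of their logarithms, read with the scatter of these readings, was 3.00, the selectivity factor.

I let the logarithm for the right-handed substrate grow in proportion to time up to 2.0 min, a risk, since Wednesday's run, with half the solid, had slowed after 50.0 s. I reckoned on 0.827 of the right-handed substrate and 0.565 of the left-handed not going into product, so I expected 30.4% product with an excess of 43.0%.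

The forecast said 29% and 48%, and that the exchange hardly takes part, in its words “so exchange is negligible”; my excess was lower. The flask gave 31.6% and 44.6%, and the exchange hardly takes part.

    partner + left-handed substrate → left-handed product (k = 0.0778 /M/s)
    partner + right-handed substrate → right-handed product (k = 0.0251 /M/s)
    left-handed substrate ⇌ achiral form (K = 0.0230, k = 0.00306 /s)
    right-handed substrate ⇌ achiral form (K = 0.0230, k = 0.00306 /s)
    solid reagent ⇌ partner, rate k5*(cs5 - [partner]) while solid is left; crystals form when [partner] > cs5 (solubility = 0.0790 M, k = 0.225 /s)
    partner ⇌ dormant form (K = 4.62, k = 0.0144 /s)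

From the 8.76% right-handed product at 2.00 min, the power 3.00 gives the flask 21.9% left-handed product, and it held 22.8%; the neighbour flask with 0.050 M solid reagent held 2.57% right-handed product, which gives 7.32% left-handed, and it held 7.57%. In the flask the half-life of the right-handed substrate by its loss to achiral form, forward rate alone, was 3.8 min, longer than the 2.0 min of the run. The exchange got 11% of the way from the excess without it to the excess with instant exchange.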